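**Plan**

- Retrosynthesis: cut the central C–C single bond of the (E,E)-butadiene (two identical dienyl iodides), then each CH=CHI unit (ring enal), then the side-chain epoxide (prenyl alkene), then the ring C2–C3 bond, and last the C4–C5 bond of the open chain.
- Enabling feature: in each cyclohexene ring (C1 = CHOH, C2 = quaternary C–CH3, C3=C4 = alkene with C4 carrying the diene, C5/C6 = CH2), C1 and C2 are the two carbons of an opened trisubstituted epoxide, and C3=C4 lies where a vinylsilane terminator keeps its double bond.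
- Forward: geraniol gives the epoxy alcohol and then the vinyl epoxide; a silyl propargyl ether gives the (Z)-iodo vinylsilane; a B-alkyl Suzuki coupling joins the chain; the epoxide-opening vinylsilane cyclization closes the ring; side-chain epoxidation, unmasking to the enal and iodo-olefination follow; the two rings are joined last.
- Stereochemistry: Sharpless epoxidation sets the epoxide that becomes C1 (C–O retained) and C2 (inverted in the cyclization); the D-fructose-derived Shi ketone sets the (R)-epoxide; syn-silylstannation fixes the vinylsilane geometry; Takai olefination and a stereoretentive coupling give the E,E-diene.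

Key step: step 7

Step 1
Reactants: 1 geraniol
Product: 2 (2S,3S)-2,3-epoxygeraniol, i.e. [(2S,3S)-3-methyl-3-(4-methylpent-3-en-1-yl)oxiran-2-yl]methanol
Conditions: Ti(OiPr)4 (5 mol%), L-(+)-diethyl tartrate (7 mol%), t-BuOOH (2 equiv), 4 Å MS, CH2Cl2, −20 °C
Reagents that add atoms: tert-butyl hydroperoxide, CC(C)(C)OO
Why: Sharpless asymmetric epoxidation, in which the allylic alcohol binds the titanium tartrate complex and L-(+)-diethyl tartrate directs oxygen to the face that gives the (2S,3S)-epoxide, while the 6,7-alkene has no directing hydroxyl and should stay untouched.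

Step 2
Reactants: 2 (2S,3S)-2,3-epoxygeraniol
Product: 3 (2R,3S)-3-methyl-3-(4-methylpent-3-en-1-yl)oxirane-2-carbaldehyde
Conditions: PhI(OAc)2 (1.1 equiv), TEMPO (10 mol%), CH2Cl2, rt; crude aldehyde used at once
Reagents that add atoms: none
Why: TEMPO/PhI(OAc)2 oxoammonium oxidation should take the primary alcohol to the aldehyde under near-neutral, water-free conditions that neither open the epoxide nor over-oxidise, the descriptor at C2 changing to R only because the formyl group now outranks C3.

Step 3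
Reactants: 3 (2R,3S)-3-methyl-3-(4-methylpent-3-en-1-yl)oxirane-2-carbaldehyde
Product: 4 (2S,3S)-3-ethenyl-2-methyl-2-(4-methylpent-3-en-1-yl)oxirane
Conditions: Ph3PCH3Br, KN(SiMe3)2, THF, −78 → 0 °C
Reagents that add atoms: methyltriphenylphosphonium bromide (as its ylide), C[P+](c1ccccc1)(c1ccccc1)c1ccccc1.[Br-]
Why: Wittig methylenation with the non-stabilised ylide is fast at low temperature, so the α-epoxy aldehyde should be olefinated before it can epimerise or open.

Step 4
Reactants: 5 tert-butyldimethyl(prop-2-yn-1-yloxy)silane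
Product: 6 (Z)-tert-butyldimethyl{[2-(tributylstannyl)-3-(trimethylsilyl)prop-2-en-1-yl]oxy}silane
Conditions: Bu3SnSiMe3 (1.1 equiv), Pd(PPh3)4 (2 mol%), THF, 65 °C
Reagents that add atoms: tributyl(trimethylsilyl)stannane, CCCC[Sn](CCCC)(CCCC)[Si](C)(C)C
Why: Palladium-catalysed silylstannation adds the Si–Sn bond syn across the terminal alkyne with silicon on the terminal and tin on the internal carbon, which fixes Me3Si cis to the position that will carry the tether.

Step 5
Reactants: 6 (Z)-tert-butyldimethyl{[2-(tributylstannyl)-3-(trimethylsilyl)prop-2-en-1-yl]oxy}silane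
Product: 7 (Z)-tert-butyl{[2-iodo-3-(trimethylsilyl)prop-2-en-1-yl]oxy}dimethylsilane
Conditions: I2 (1.05 equiv), CH2Cl2, 0 °C
Reagents that add atoms: iodine, II
Why: Iododestannylation, an electrophilic ipso-substitution that is much faster at the C–Sn than at the C–Si bond and goes with retention, so the Z geometry (iodine cis to Me3Si) should carry over.

Step 6
Reactants: 4 (2S,3S)-3-ethenyl-2-methyl-2-(4-methylpent-3-en-1-yl)oxirane; 7 (Z)-tert-butyl{[2-iodo-3-(trimethylsilyl)prop-2-en-1-yl]oxy}dimethylsilane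
Product: 9 tert-butyldimethyl{[(2E)-2-{2-[(2S,3S)-3-methyl-3-(4-methylpent-3-en-1-yl)oxiran-2-yl]ethyl}-3-(trimethylsilyl)prop-2-en-1-yl]oxy}silane, via alkylborane 8 (not isolated)
Conditions: 9-BBN (1.2 equiv), THF, 0 °C → rt; then 7, PdCl2(dppf)·CH2Cl2 (5 mol%), AsPh3 (10 mol%), Cs2CO3, DMF/H2O, rt
Reagents that add atoms: none
Why: B-alkyl Suzuki–Miyaura coupling, in which the bulky, weakly Lewis-acidic 9-BBN should add anti-Markovnikov to the monosubstituted vinyl group only (trisubstituted alkene and epoxide left alone) and the primary alkyl group is then transferred under base to the alkenylpalladium iodide with retention of alkene geometry, leaving Me3Si cis to the new tether.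

Step 7
Reactants: 9 tert-butyldimethyl{[(2E)-2-{2-[(2S,3S)-3-methyl-3-(4-methylpent-3-en-1-yl)oxiran-2-yl]ethyl}-3-(trimethylsilyl)prop-2-en-1-yl]oxy}silane
Product: 10 (1S,2S)-4-{[(tert-butyldimethylsilyl)oxy]methyl}-2-methyl-2-(4-methylpent-3-en-1-yl)cyclohex-3-en-1-ol
Conditions: MeAlCl2 (1.5 equiv), CH2Cl2, −78 °C; Et3N, then aq. NaHCO3
Reagents that add atoms: none
Why: MeAlCl2 binds the epoxide oxygen and weakens the tertiary C–O bond, the silicon-bearing alkene carbon attacks that carbon from the side opposite the oxygen in a chair-like transition state, and the β-silyl cation at C4 loses Me3Si to chloride to leave the C3=C4 alkene. The closest known reaction type is the Lewis-acid epoxide-initiated cation–olefin cyclization with silicon-directed termination (ipso-substitution of a vinylsilane), of which the allylsilane version is the more common. The six-membered ring closes in the 6-endo mode with respect to the alkene and endo with respect to the epoxide, so both alkene carbons and both epoxide carbons end up in the ring. C2 is set by stereospecific inversion at the tertiary epoxide carbon and C1 keeps its Sharpless-derived C–O bond, which should give the cis (1S,2S) methyl/hydroxyl pair. The step needs attack through C3 and an alkene that stays at C3=C4: attack through C4 would give a five-membered ring and a cation α to silicon, silicon cis to the tether is the geometry that ipso-substitution within a six-membered ring requires, and the prenyl alkene could reach the tertiary carbon only through a four-membered or an anti-Markovnikov five-membered closure.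

Step 8
Reactants: 10 (1S,2S)-4-{[(tert-butyldimethylsilyl)oxy]methyl}-2-methyl-2-(4-methylpent-3-en-1-yl)cyclohex-3-en-1-ol
Product: 11 (1S,2S)-4-{[(tert-butyldimethylsilyl)oxy]methyl}-2-{2-[(2R)-3,3-dimethyloxiran-2-yl]ethyl}-2-methylcyclohex-3-en-1-ol
Conditions: D-fructose-derived Shi ketone (30 mol%), KHSO5 (as Oxone), K2CO3, Bu4NHSO4, MeCN/CH2(OMe)2, aq. Na2B4O7 buffer, 0 °C
Reagents that add atoms: potassium peroxymonosulfate, [K+].[O-]S(=O)(=O)OO
Why: Shi epoxidation, in which the chiral dioxirane should attack the electron-rich, unhindered prenyl alkene through the spiro transition state that gives the (R)-epoxide under catalyst control, while the ring alkene is shielded by the neighbouring quaternary carbon and deactivated by its allylic oxygen.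

Step 9
Reactants: 11 (1S,2S)-4-{[(tert-butyldimethylsilyl)oxy]methyl}-2-{2-[(2R)-3,3-dimethyloxiran-2-yl]ethyl}-2-methylcyclohex-3-en-1-ol
Product: 12 (1S,2S)-2-{2-[(2R)-3,3-dimethyloxiran-2-yl]ethyl}-4-(hydroxymethyl)-2-methylcyclohex-3-en-1-ol
Conditions: Bu4NF (1.2 equiv), THF, 0 °C → rt
Reagents that add atoms: none
Why: Fluoride-mediated desilylation, driven by the strong Si–F bond, should free the primary alcohol under basic conditions that the acid-sensitive hydroxy epoxide tolerates.

Step 10
Reactants: 12 (1S,2S)-2-{2-[(2R)-3,3-dimethyloxiran-2-yl]ethyl}-4-(hydroxymethyl)-2-methylcyclohex-3-en-1-ol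
Product: 13 (3S,4S)-3-{2-[(2R)-3,3-dimethyloxiran-2-yl]ethyl}-4-hydroxy-3-methylcyclohex-1-ene-1-carbaldehyde
Conditions: MnO2 (activated, excess), CH2Cl2, rt
Reagents that add atoms: none
Why: MnO2 oxidation is selective for allylic alcohols, so the primary allylic hydroxyl should become the enal while the saturated secondary hydroxyl and the epoxide do not react.

Step 11
Reactants: 13 (3S,4S)-3-{2-[(2R)-3,3-dimethyloxiran-2-yl]ethyl}-4-hydroxy-3-methylcyclohex-1-ene-1-carbaldehyde
Product: 14 (1S,2S)-2-{2-[(2R)-3,3-dimethyloxiran-2-yl]ethyl}-4-[(E)-2-iodoethenyl]-2-methylcyclohex-3-en-1-ol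
Conditions: CrCl2 (6 equiv), CHI3 (2 equiv), THF/1,4-dioxane, 0 °C → rt
Reagents that add atoms: iodoform, IC(I)I
Why: Takai olefination, in which the gem-dichromium species from CHI3 and CrCl2 adds to the aldehyde and anti elimination should give the (E)-iodoalkene, a reagent that tolerates free hydroxyl groups.

Step 12
Reactants: 14 (1S,2S)-2-{2-[(2R)-3,3-dimethyloxiran-2-yl]ethyl}-4-[(E)-2-iodoethenyl]-2-methylcyclohex-3-en-1-ol (two molecules)
Product: 16 target CNP0229121.5 (the C2-symmetric bis-cyclohexenol joined through a (1E,3E)-buta-1,3-diene-1,4-diyl unit), via dienyl pinacol boronate 15 (not isolated)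
Conditions: B2pin2 (0.5 equiv), PdCl2(dppf)·CH2Cl2 (5 mol%), K3PO4, DMF/H2O, 50 °C, degassed
Reagents that add atoms: none
Why: One-pot Miyaura borylation/Suzuki–Miyaura coupling, in which half of the iodide is borylated and the resulting (E)-dienylboronate couples with the remaining iodide, both partners keeping their geometry, so the central bond of the (E,E)-diene should form without touching the stereocentres.

**Compound list**

1 | geraniol, (2E)-3,7-dimethylocta-2,6-dien-1-ol | CC(C)=CCC/C(C)=C/CO | starting material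
2 | (2S,3S)-2,3-epoxygeraniol, [(2S,3S)-3-methyl-3-(4-methylpent-3-en-1-yl)oxiran-2-yl]methanol | OC[C@@H]1O[C@@]1(C)CCC=C(C)C | intermediate
3 | (2R,3S)-3-methyl-3-(4-methylpent-3-en-1-yl)oxirane-2-carbaldehyde | O=C[C@@H]1O[C@@]1(C)CCC=C(C)C | intermediate
4 | (2S,3S)-3-ethenyl-2-methyl-2-(4-methylpent-3-en-1-yl)oxirane | C=C[C@@H]1O[C@@]1(C)CCC=C(C)C | intermediate
5 | tert-butyldimethyl(prop-2-yn-1-yloxy)silane | C#CCO[Si](C)(C)C(C)(C)C | starting material
6 | (Z)-tert-butyldimethyl{[2-(tributylstannyl)-3-(trimethylsilyl)prop-2-en-1-yl]oxy}silane | C[Si](C)(C)/C=C(/CO[Si](C)(C)C(C)(C)C)[Sn](CCCC)(CCCC)CCCC | intermediate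
7 | (Z)-tert-butyl{[2-iodo-3-(trimethylsilyl)prop-2-en-1-yl]oxy}dimethylsilane | C[Si](C)(C)/C=C(/CO[Si](C)(C)C(C)(C)C)I | intermediate
8 | 9-{2-[(2S,3S)-3-methyl-3-(4-methylpent-3-en-1-yl)oxiran-2-yl]ethyl}-9-borabicyclo[3.3.1]nonane | C(CB1C2CCCC1CCC2)[C@@H]1O[C@@]1(C)CCC=C(C)C | intermediate (not isolated)
9 | tert-butyldimethyl{[(2E)-2-{2-[(2S,3S)-3-methyl-3-(4-methylpent-3-en-1-yl)oxiran-2-yl]ethyl}-3-(trimethylsilyl)prop-2-en-1-yl]oxy}silane | C[Si](C)(C)/C=C(/CO[Si](C)(C)C(C)(C)C)CC[C@@H]1O[C@@]1(C)CCC=C(C)C | intermediate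
10 | (1S,2S)-4-{[(tert-butyldimethylsilyl)oxy]methyl}-2-methyl-2-(4-methylpent-3-en-1-yl)cyclohex-3-en-1-ol | CC(C)(C)[Si](C)(C)OCC1=C[C@](C)(CCC=C(C)C)[C@@H](O)CC1 | intermediate
11 | (1S,2S)-4-{[(tert-butyldimethylsilyl)oxy]methyl}-2-{2-[(2R)-3,3-dimethyloxiran-2-yl]ethyl}-2-methylcyclohex-3-en-1-ol | CC(C)(C)[Si](C)(C)OCC1=C[C@](C)(CC[C@H]2OC2(C)C)[C@@H](O)CC1 | intermediate
12 | (1S,2S)-2-{2-[(2R)-3,3-dimethyloxiran-2-yl]ethyl}-4-(hydroxymethyl)-2-methylcyclohex-3-en-1-ol | OCC1=C[C@](C)(CC[C@H]2OC2(C)C)[C@@H](O)CC1 | intermediate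
13 | (3S,4S)-3-{2-[(2R)-3,3-dimethyloxiran-2-yl]ethyl}-4-hydroxy-3-methylcyclohex-1-ene-1-carbaldehyde | O=CC1=C[C@](C)(CC[C@H]2OC2(C)C)[C@@H](O)CC1 | intermediate
14 | (1S,2S)-2-{2-[(2R)-3,3-dimethyloxiran-2-yl]ethyl}-4-[(E)-2-iodoethenyl]-2-methylcyclohex-3-en-1-ol | I/C=C/C1=C[C@](C)(CC[C@H]2OC2(C)C)[C@@H](O)CC1 | intermediate
15 | (1S,2S)-2-{2-[(2R)-3,3-dimethyloxiran-2-yl]ethyl}-2-methyl-4-[(E)-2-(4,4,5,5-tetramethyl-1,3,2-dioxaborolan-2-yl)ethenyl]cyclohex-3-en-1-ol | CC1(C)OB(/C=C/C2=C[C@](C)(CC[C@H]3OC3(C)C)[C@@H](O)CC2)OC1(C)C | intermediate (not isolated)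
16 | (1S,1'S,2S,2'S)-4,4'-[(1E,3E)-buta-1,3-diene-1,4-diyl]bis(2-{2-[(2R)-3,3-dimethyloxiran-2-yl]ethyl}-2-methylcyclohex-3-en-1-ol), CNP0229121.5 | CC1(C)O[C@@H]1CC[C@@]1(C)C=C(/C=C/C=C/C2=C[C@](C)(CC[C@H]3OC3(C)C)[C@@H](O)CC2)CC[C@@H]1O | target

**Step count**

Total: 12 steps. Longest linear sequence: 10 steps (steps 1–3 and 6–12, geraniol to the target).

**Steps most likely to fail**

Step 7. The aluminium-activated epoxide may be consumed faster than the carbon–carbon bond forms, by 1,2-hydride shift to the ketone, by chloride opening, or by attack of the silyl ether oxygen; the allylic oxygen lowers the nucleophilicity of the vinylsilane and makes this more likely. The fallback makes the same C2–C3 bond intermolecularly, again with inversion at the tertiary epoxide carbon, and closes the ring by metathesis. It sets out from epoxy alcohol 2 and comes back at 11.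
- Hydroxyl-directed opening of 2 at its tertiary carbon with diethyl[(trimethylsilyl)ethynyl]aluminium (from Me3SiC≡CH, n-BuLi and Et2AlCl; toluene, 0 °C) would give (2R,3S)-3-methyl-3-(4-methylpent-3-en-1-yl)-5-(trimethylsilyl)pent-4-yne-1,2-diol F1.
- NaH and 1-(p-tolylsulfonyl)imidazole would close the terminal epoxide, (2R)-2-[(3S)-3,7-dimethyl-1-(trimethylsilyl)oct-6-en-1-yn-3-yl]oxirane F2.
- CuI-catalysed opening with 2-{[(tert-butyldimethylsilyl)oxy]methyl}prop-2-en-1-ylmagnesium chloride would give (5S,6S)-2-{[(tert-butyldimethylsilyl)oxy]methyl}-6,10-dimethyl-6-[(trimethylsilyl)ethynyl]undeca-1,9-dien-5-ol F3.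
- K2CO3 in MeOH would free the alkyne, (5S,6S)-2-{[(tert-butyldimethylsilyl)oxy]methyl}-6-ethynyl-6,10-dimethylundeca-1,9-dien-5-ol F4.
- Semi-hydrogenation over Pd/CaCO3–Pb(OAc)2 with quinoline would give (5S,6S)-2-{[(tert-butyldimethylsilyl)oxy]methyl}-6-ethenyl-6,10-dimethylundeca-1,9-dien-5-ol F5.
- Shi epoxidation as in step 8 would give (5S,6S)-2-{[(tert-butyldimethylsilyl)oxy]methyl}-8-[(2R)-3,3-dimethyloxiran-2-yl]-6-ethenyl-6-methyloct-1-en-5-ol F6. This is placed before the metathesis so that the prenyl alkene cannot close a cyclopentene with the vinyl group.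
- Ring-closing metathesis with the second-generation Grubbs catalyst would form C3=C4 and deliver 11.

Step 6. Transmetallation of the primary alkylborane onto the hindered alkenylpalladium iodide (flanked by a cis Me3Si group and a silyloxymethyl group) may be slow, so that protodeboronation and β-hydride elimination of the alkyl group take over. The fallback reverses the roles of the partners and uses copper in place of palladium. It sets out from alkylborane 8 (made from 4 as in step 6) and iodide 7 and comes back at 9.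
- Iodinolysis of 8 (I2, NaOMe, MeOH/THF, 0 °C) would give (2S,3S)-3-(2-iodoethyl)-2-methyl-2-(4-methylpent-3-en-1-yl)oxirane F7.
- Iodine–magnesium exchange on 7 (iPrMgCl·LiCl, THF, −40 °C) would give, with retention of geometry, (Z)-{3-[(tert-butyldimethylsilyl)oxy]-1-(trimethylsilyl)prop-1-en-2-yl}magnesium chloride F8.
- Li2CuCl4-catalysed coupling of the two (THF, −40 → 0 °C) would give 9; the trisubstituted epoxide is a far poorer electrophile than the primary iodide.

Step 11. The Lewis-acidic chromium halides may open the acid-sensitive trisubstituted epoxide during the slow olefination (halohydrin formation, or cyclisation of the C1 hydroxyl onto the epoxide), and E selectivity may erode. The fallback builds the same (E)-dienyl unit from an alkyne without chromium. It sets out from 13 and comes back at 15.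
- Ohira–Bestmann homologation (dimethyl (1-diazo-2-oxopropyl)phosphonate, K2CO3, MeOH, 0 °C → rt) would give (1S,2S)-2-{2-[(2R)-3,3-dimethyloxiran-2-yl]ethyl}-4-ethynyl-2-methylcyclohex-3-en-1-ol F9.
- Zirconium-catalysed syn hydroboration with HBpin (Cp2Zr(H)Cl 5 mol%, Et3N, CH2Cl2) would give the (E)-boronate 15.
- 15 would then be dimerised by palladium-catalysed oxidative homocoupling (Pd(OAc)2, K2CO3, O2), which takes the place of step 12 and ends at 16.

**Further compounds**

F1 | step 7 | (2R,3S)-3-methyl-3-(4-methylpent-3-en-1-yl)-5-(trimethylsilyl)pent-4-yne-1,2-diol | OC[C@H](O)[C@@](C)(CCC=C(C)C)C#C[Si](C)(C)C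
F2 | step 7 | (2R)-2-[(3S)-3,7-dimethyl-1-(trimethylsilyl)oct-6-en-1-yn-3-yl]oxirane | C1O[C@@H]1[C@@](C)(CCC=C(C)C)C#C[Si](C)(C)C
F3 | step 7 | (5S,6S)-2-{[(tert-butyldimethylsilyl)oxy]methyl}-6,10-dimethyl-6-[(trimethylsilyl)ethynyl]undeca-1,9-dien-5-ol | C=C(CO[Si](C)(C)C(C)(C)C)CC[C@H](O)[C@@](C)(CCC=C(C)C)C#C[Si](C)(C)C
F4 | step 7 | (5S,6S)-2-{[(tert-butyldimethylsilyl)oxy]methyl}-6-ethynyl-6,10-dimethylundeca-1,9-dien-5-ol | C=C(CO[Si](C)(C)C(C)(C)C)CC[C@H](O)[C@@](C)(CCC=C(C)C)C#C
F5 | step 7 | (5S,6S)-2-{[(tert-butyldimethylsilyl)oxy]methyl}-6-ethenyl-6,10-dimethylundeca-1,9-dien-5-ol | C=C(CO[Si](C)(C)C(C)(C)C)CC[C@H](O)[C@@](C)(CCC=C(C)C)C=C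
F6 | step 7 | (5S,6S)-2-{[(tert-butyldimethylsilyl)oxy]methyl}-8-[(2R)-3,3-dimethyloxiran-2-yl]-6-ethenyl-6-methyloct-1-en-5-ol | C=C(CO[Si](C)(C)C(C)(C)C)CC[C@H](O)[C@@](C)(CC[C@H]1OC1(C)C)C=C
F7 | step 6 | (2S,3S)-3-(2-iodoethyl)-2-methyl-2-(4-methylpent-3-en-1-yl)oxirane | ICC[C@@H]1O[C@@]1(C)CCC=C(C)C
F8 | step 6 | (Z)-{3-[(tert-butyldimethylsilyl)oxy]-1-(trimethylsilyl)prop-1-en-2-yl}magnesium chloride | C[Si](C)(C)/C=C(/CO[Si](C)(C)C(C)(C)C)[Mg]Cl
F9 | step 11 | (1S,2S)-2-{2-[(2R)-3,3-dimethyloxiran-2-yl]ethyl}-4-ethynyl-2-methylcyclohex-3-en-1-ol | C#CC1=C[C@](C)(CC[C@H]2OC2(C)C)[C@@H](O)CC1
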